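**Retrosynthetic overview**

1. The spiro ketal carbon of ring A is cut at both C–O bonds; the last step joins the cage β-hydroxy acid to a hydroxy-pyranoquinone by ester formation and oxa-Michael closure of the spiro 1,3-dioxan-4-one.
2. The oxolane is cut at the O–C bond of the prenylated quaternary carbon, which is closed by trivalent-iodine oxidation of a silyl enol ether with the CMe2 oxygen as nucleophile.
3. Key disconnection: the enoate bridge C=C–C(=O)O of the bicyclo[2.2.2]octene joins the carbinol bridgehead to the O-bearing bridgehead, and that oxygen is tied to the ester carbonyl through the O–C–O carbon of the dioxanone. An O–CH2–O–C(=O) tether between a dienol oxygen and a propiolate therefore closes the bicyclo[2.2.2]octadiene and the 1,3-dioxan-4-one in one intramolecular Diels–Alder reaction.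
4. The cyclohexadiene comes from (−)-β-pinene. Nopinone is opened at the ketone stage to a regiodefined enol acetate, because the enone could open at the other cyclobutane bond. This keeps the single stereocentre and directs the first oxygen to the future carbinol bridgehead. Then follow the 1,3-dione, C-prenylation, the O-tether and the silyl dienol ether.
5. Order of rings: cyclohexane (from pinene); dioxanone together with bicyclo[2.2.2]octadiene (key step); oxolane; 2H-pyran of ring A (made separately); spiro dioxanone last.

Key step: step 12

Assumption: the spiro ketal carbon and the neighbouring prenyl-bearing CH of ring A are formed last under equilibrating acid conditions, and the configuration of the target is taken to be the more stable one at both centres.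

**Route**

Step 1
Reactants: 1 (−)-β-pinene
Product: 2 (+)-nopinone [(1R,5S)-6,6-dimethylbicyclo[3.1.1]heptan-2-one]
Conditions: O3, CH2Cl2–MeOH, −78 °C; then Me2S, −78 °C → rt
Reagents that add atoms: ozone, O=[O+][O-]
Why: Ozonolysis with reductive work-up cleaves only the exocyclic 1,1-disubstituted alkene and leaves both ring stereocentres untouched.

Step 2
Reactants: 2 (+)-nopinone
Product: 3 (S)-4-(2-acetoxypropan-2-yl)cyclohex-1-en-1-yl acetate
Conditions: Ac2O, BF3·OEt2, Zn(OAc)2, rt
Reagents that add atoms: acetic anhydride, CC(=O)OC(C)=O
Why: Lewis acid-promoted fragmentation of the cyclobutyl ketone breaks the C-1–C-6 bond that gives the tertiary cation (trapped by acetate) and acetylates the enolate where it forms, so the enol double bond lies toward the former bridgehead and the surviving stereocentre (former C-5) is untouched; the saturated ketone is used because it can open only in this sense, whereas the derived enone could also open at the vinylogous bond and leave the side chain on the other bridgehead.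

Step 3
Reactants: 3 (S)-4-(2-acetoxypropan-2-yl)cyclohex-1-en-1-yl acetate
Product: 4 (4S)-2-hydroxy-4-(2-hydroxypropan-2-yl)cyclohexan-1-one (mixture of C-2 epimers)
Conditions: MeLi (4 equiv), THF, −78 → 0 °C; then 2-(phenylsulfonyl)-3-phenyloxaziridine, −78 °C; H2O
Reagents that add atoms: 2-(phenylsulfonyl)-3-phenyloxaziridine, O=S(=O)(N1OC1c1ccccc1)c1ccccc1
Why: MeLi cleaves the enol acetate to the lithium enolate without loss of its position (and removes the tertiary acetate), and hydroxylation of this enolate with the N-sulfonyloxaziridine (Davis oxidation) places the oxygen on the former bridgehead carbon; the new carbinol centre is of no consequence because this carbon becomes sp2 in step 11.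

Step 4
Reactants: 4 (4S)-2-hydroxy-4-(2-hydroxypropan-2-yl)cyclohexan-1-one
Product: 5 (4S)-2-(triethylsilyloxy)-4-[2-(triethylsilyloxy)propan-2-yl]cyclohexan-1-one
Conditions: TESOTf, 2,6-lutidine, CH2Cl2, −78 → 0 °C
Reagents that add atoms: triethylsilyl trifluoromethanesulfonate (TESOTf), CC[Si](CC)(CC)OS(=O)(=O)C(F)(F)F
Why: Silyl triflate with a hindered pyridine base silylates both the secondary and the tertiary alcohol (silyl ether formation) without touching a stereocentre.

Step 5
Reactants: 5 (4S)-2-(triethylsilyloxy)-4-[2-(triethylsilyloxy)propan-2-yl]cyclohexan-1-one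
Product: 7 (4R)-6-(triethylsilyloxy)-4-[2-(triethylsilyloxy)propan-2-yl]cyclohex-2-en-1-one, via trimethylsilyl enol ether 6 (not isolated)
Conditions: LiN(iPr)2, TMSCl, THF, −78 °C; then Pd(OAc)2, MeCN, rt
Reagents that add atoms: none
Why: Kinetic deprotonation of the α-silyloxy ketone takes place at the unsubstituted α-CH2, and Saegusa–Ito oxidation of the silyl enol ether with divalent palladium puts the enone on the side of the ring that carries the side chain; C-4 is not involved.

Step 6
Reactants: 7 (4R)-6-(triethylsilyloxy)-4-[2-(triethylsilyloxy)propan-2-yl]cyclohex-2-en-1-one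
Product: 8 (4R)-2,3-epoxy-6-(triethylsilyloxy)-4-[2-(triethylsilyloxy)propan-2-yl]cyclohexan-1-one (epoxide expected anti to the C-4 side chain)
Conditions: t-BuOOH, benzyltrimethylammonium hydroxide (cat.), THF, 0 °C
Reagents that add atoms: tert-butyl hydroperoxide, CC(C)(C)OO
Why: Weitz–Scheffer nucleophilic epoxidation of the enone under a short, cold, catalytic-base regime that should not enolise toward C-4; both epoxide centres disappear in step 7.

Step 7
Reactants: 8 (4R)-2,3-epoxy-6-(triethylsilyloxy)-4-[2-(triethylsilyloxy)propan-2-yl]cyclohexan-1-one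
Product: 9 (6S)-4-(triethylsilyloxy)-6-[2-(triethylsilyloxy)propan-2-yl]cyclohexane-1,3-dione (enolised)
Conditions: Pd(PPh3)4 (cat.), 1,2-bis(diphenylphosphino)ethane (cat.), toluene, 80 °C
Reagents that add atoms: none
Why: Zerovalent palladium-catalysed isomerisation of the α,β-epoxy ketone to the β-diketone (oxidative addition at the Cα–O bond, β-hydride elimination from the carbinol carbon, reductive elimination); the C-6 centre is kept because the dione rests as its C-2 enol and does not enolise toward C-6 under neutral conditions.

Step 8
Reactants: 9 (6S)-4-(triethylsilyloxy)-6-[2-(triethylsilyloxy)propan-2-yl]cyclohexane-1,3-dione; 10 prenyl bromide (1-bromo-3-methylbut-2-ene)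
Product: 11 (6S)-2-(3-methylbut-2-en-1-yl)-4-(triethylsilyloxy)-6-[2-(triethylsilyloxy)propan-2-yl]cyclohexane-1,3-dione (enolised)
Conditions: iPr2NEt, Pd(PPh3)4 (cat.), THF, rt
Reagents that add atoms: none
Why: Tsuji–Trost allylation, in which the soft dione carbon attacks the π-prenyl palladium complex at its unsubstituted terminus and any O-prenyl enol ether is re-ionised by zerovalent palladium, so the C-2 prenyl dione accumulates; the mono-anion does not epimerise C-6.

Step 9
Reactants: 12 propiolic acid
Product: 13 chloromethyl prop-2-ynoate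
Conditions: ClCH2OSO2Cl, NaHCO3, Bu4NHSO4 (cat.), CH2Cl2–H2O, rt
Reagents that add atoms: chloromethyl chlorosulfate, ClCOS(Cl)(=O)=O
Why: Phase-transfer alkylation of the carboxylate by chloromethyl chlorosulfate (attack at carbon, loss of chlorosulfate) is the usual way to chloromethyl esters and leaves the alkyne untouched.

Step 10
Reactants: 11 (6S)-2-(3-methylbut-2-en-1-yl)-4-(triethylsilyloxy)-6-[2-(triethylsilyloxy)propan-2-yl]cyclohexane-1,3-dione; 13 chloromethyl prop-2-ynoate
Product: 14 {[(6R)-2-(3-methylbut-2-en-1-yl)-3-oxo-4-(triethylsilyloxy)-6-[2-(triethylsilyloxy)propan-2-yl]cyclohex-1-en-1-yl]oxy}methyl prop-2-ynoate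
Conditions: Cs2CO3, DMF, 0 °C → rt
Reagents that add atoms: none
Why: Williamson-type O-alkylation of the caesium enolate of the 2-substituted 1,3-dione by the SN2-reactive chloromethyl ester (C-alkylation would have to build a quaternary C-2); the enolate has two oxygens, and the isomer alkylated at the oxygen on C-3 is expected as a by-product of at least comparable weight, which is removed by chromatography and cleaved back to 11 with aqueous base; no stereocentre is formed.

Step 11
Reactants: 14 {[(6R)-2-(3-methylbut-2-en-1-yl)-3-oxo-4-(triethylsilyloxy)-6-[2-(triethylsilyloxy)propan-2-yl]cyclohex-1-en-1-yl]oxy}methyl prop-2-ynoate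
Product: 15 {[(6R)-3-(tert-butyldimethylsilyloxy)-2-(3-methylbut-2-en-1-yl)-4-(triethylsilyloxy)-6-[2-(triethylsilyloxy)propan-2-yl]cyclohexa-1,3-dien-1-yl]oxy}methyl prop-2-ynoate
Conditions: TBSOTf, iPr2NEt, CH2Cl2, −78 → −20 °C
Reagents that add atoms: tert-butyldimethylsilyl trifluoromethanesulfonate (TBSOTf), CC(C)(C)[Si](C)(C)OS(=O)(=O)C(F)(F)F
Why: Soft enolisation, in which O-silylation of the vinylogous ester carbonyl gives a dioxy-allyl cation that the amine deprotonates at C-4 (activated by its silyloxy group and less hindered than C-6–H), gives the 2-silyloxy-1,3-diene without strong base, so the terminal alkyne, the acylal ester and the C-6 stereocentre should survive.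

Step 12
Reactants: 15 {[(6R)-3-(tert-butyldimethylsilyloxy)-2-(3-methylbut-2-en-1-yl)-4-(triethylsilyloxy)-6-[2-(triethylsilyloxy)propan-2-yl]cyclohexa-1,3-dien-1-yl]oxy}methyl prop-2-ynoate
Product: 16 Diels–Alder adduct: bicyclo[2.2.2]octa-2,5-diene with C-1 (bridgehead O) and C-6 joined by O–CH2–O–C(=O) as a fused 1,3-dioxan-4-one; C-2 prenyl; C-3 OTBS; C-4 bridgehead OTES; C-8 CMe2OTES syn to the C-2/C-3 bridge
Conditions: toluene (high dilution), 2,6-di-tert-butyl-4-methylphenol (trace), 90 °C
Reagents that add atoms: none
Why: Thermal, concerted but asynchronous [4+2] addition of the ester-activated alkyne to the electron-rich 1,3,4-trioxygenated diene, the intramolecular counterpart of the known Diels–Alder reactions of 2-silyloxycyclohexa-1,3-dienes with alkynoates and of ester-tethered intramolecular Diels–Alder reactions. The bicyclo[2.2.2]octadiene closes by bond formation at both diene termini (C-1 to the ester-bearing alkyne carbon, C-4 to the alkyne CH), and the 1,3-dioxan-4-one closes at the same time as the ring that contains the four-atom O–CH2–O–C(=O) tether, which has to take up the s-cis ester conformation. The two new stereocentres are the bridgeheads; both follow from the diene face that is attacked, and this is fixed by the C-6 stereocentre, whose silyloxyisopropyl group sits pseudoaxial (allylic strain with the C-1 oxygen substituent) and blocks one face, so the alkyne adds anti and the CMe2 group ends up over the enol ether bridge. Regiochemistry is enforced by the tether and agrees with the electronic preference (most nucleophilic terminus C-4 to the β-carbon of the propiolate). The step needs this anti facial selectivity and chemoselectivity against cycloreversion of the adduct (Alder–Rickert loss of the saturated bridge), which is why the temperature is held at 90 °C and acid is excluded.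

Step 13
Reactants: 16 Diels–Alder adduct
Product: 17 oxolane ketone: CMe2 oxygen bonded to the prenylated carbon C-2 (now quaternary); C-3 ketone; dioxanone and bridgehead OTES unchanged
Conditions: PhI(OCOCF3)2, 2,6-di-tert-butylpyridine, CH2Cl2, −78 → −30 °C
Reagents that add atoms: none
Why: Umpolung of the silyl enol ether by trivalent iodine (hypervalent-iodine α-oxygenation of enol silanes, here with an internal oxygen nucleophile): the activated enol ether is attacked at its prenylated carbon in a 5-exo closure by the neighbouring CMe2 silyl ether oxygen, which can reach only the face on which it is held, so the new quaternary centre is set cis-fused by the substrate while iodobenzene and both silyl groups are lost.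

Step 14
Reactants: 17 oxolane ketone
Product: 18 bridgehead alcohol (17 without the triethylsilyl group)
Conditions: HF·pyridine, pyridine, THF, 0 °C → rt
Reagents that add atoms: none
Why: Fluoride cleavage of the remaining bridgehead triethylsilyl ether; acylal, ketone and alkenes should be inert to buffered HF·pyridine.

Step 15
Reactants: 18 bridgehead alcohol
Product: 19 cage β-hydroxy acid (carboxylic acid on the alkene carbon next to the free bridgehead carbinol; second bridgehead OH free)
Conditions: LiOH, THF–H2O, 0 °C; then dilute HCl to pH 3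
Reagents that add atoms: lithium hydroxide, [Li+].[OH-]
Why: Saponification of the activated acyloxymethyl (acylal) ester, after which the hemiacetal on the bridgehead oxygen loses formaldehyde; short contact at 0 °C is chosen to avoid retro-aldol opening of the β-hydroxy ketone.

Step 16
Reactants: 20 2,6-dimethoxy-1,4-benzoquinone
Product: 21 2,6-dihydroxy-1,4-benzoquinone
Conditions: NaOH (aq), THF, 0 °C → rt; then HCl
Reagents that add atoms: sodium hydroxide, [Na+].[OH-]
Why: Addition–elimination of hydroxide at the two vinylogous ester carbons of the methoxyquinone (vinylogous ester saponification) gives the dihydroxyquinone on acidification.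

Step 17
Reactants: 21 2,6-dihydroxy-1,4-benzoquinone; 22 3-methylbut-2-enal
Product: 23 7-hydroxy-2,2-dimethyl-2H-chromene-5,8-dione
Conditions: ethylenediammonium diacetate (cat.), toluene, 80 °C
Reagents that add atoms: none
Why: Knoevenagel condensation of the enal at the nucleophilic CH next to an enolic OH, followed by 6π-oxa-electrocyclisation of the dienone, closes the 2,2-dimethyl-2H-pyran on the hydroxyl oxygen with the para-quinone retained; the substrate is symmetric, so one equivalent of enal should give the mono-annulated quinone.

Step 18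
Reactants: 23 7-hydroxy-2,2-dimethyl-2H-chromene-5,8-dione; 10 prenyl bromide
Product: 24 7-hydroxy-2,2-dimethyl-6-(3-methylbut-2-en-1-yl)-2H-chromene-5,8-dione
Conditions: LiH, DMSO, rt
Reagents that add atoms: none
Why: C-Alkylation of the lithium salt of the 2-hydroxy-1,4-quinone at the carbon between carbonyl and enol (the way lapachol-type prenyl hydroxyquinones are made); O-prenylation is the expected side reaction.

Step 19
Reactants: 19 cage β-hydroxy acid; 24 7-hydroxy-2,2-dimethyl-6-(3-methylbut-2-en-1-yl)-2H-chromene-5,8-dione
Product: 26 CNP0222516.1 (target), via acyloxyquinone 25 (not isolated)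
Conditions: EDC·HCl, 4-(dimethylamino)pyridine (cat.), CH2Cl2, −20 °C; then camphor-10-sulfonic acid (cat.), 4 Å molecular sieves, 0 °C → rt
Reagents that add atoms: none
Why: Proposed new method: carbodiimide esterification (Steglich type) acylates the acidic 7-OH of the hydroxyquinone; in 25 the bridgehead tertiary alcohol sits β to the ester carbonyl and, under acid catalysis, should add to the acyloxy-bearing quinone carbon C-7 in a six-membered oxa-Michael closure, after which the C-5 enol ketonises at C-6, so that C-7 becomes the spiro carbon of a 1,3-dioxan-4-one; the closest known reactions are acid-catalysed oxa-Michael additions to quinones and the formation of 1,3-dioxan-4-ones from β-hydroxy acids and ketones (C-7 is a carbonyl of the triketone tautomer of 24); both new centres form under equilibrating conditions (reversible ring closure, enolisable C-6–H) and are expected to settle in the more stable arrangement.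

**Compound list**

1 | (−)-β-pinene | C=C1CC[C@H]2C[C@@H]1C2(C)C | starting material
2 | (+)-nopinone | O=C1CC[C@H]2C[C@@H]1C2(C)C | intermediate
3 | (S)-4-(2-acetoxypropan-2-yl)cyclohex-1-en-1-yl acetate | CC(=O)OC1=CC[C@H](CC1)C(C)(C)OC(C)=O | intermediate
4 | (4S)-2-hydroxy-4-(2-hydroxypropan-2-yl)cyclohexan-1-one (C-2 epimers) | O=C1CC[C@@H](CC1O)C(C)(C)O | intermediate
5 | (4S)-2-(triethylsilyloxy)-4-[2-(triethylsilyloxy)propan-2-yl]cyclohexan-1-one (C-2 epimers) | O=C1CC[C@@H](CC1O[Si](CC)(CC)CC)C(C)(C)O[Si](CC)(CC)CC | intermediate
6 | trimethylsilyl enol ether of 5 (double bond toward the unsubstituted α-carbon) | C[Si](C)(C)OC1=CC[C@@H](CC1O[Si](CC)(CC)CC)C(C)(C)O[Si](CC)(CC)CC | intermediate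
7 | (4R)-6-(triethylsilyloxy)-4-[2-(triethylsilyloxy)propan-2-yl]cyclohex-2-en-1-one (C-6 epimers) | O=C1C=C[C@@H](CC1O[Si](CC)(CC)CC)C(C)(C)O[Si](CC)(CC)CC | intermediate
8 | (4R)-2,3-epoxy-6-(triethylsilyloxy)-4-[2-(triethylsilyloxy)propan-2-yl]cyclohexan-1-one | O=C1C2OC2[C@@H](CC1O[Si](CC)(CC)CC)C(C)(C)O[Si](CC)(CC)CC | intermediate
9 | (6S)-4-(triethylsilyloxy)-6-[2-(triethylsilyloxy)propan-2-yl]cyclohexane-1,3-dione | O=C1CC(=O)[C@@H](CC1O[Si](CC)(CC)CC)C(C)(C)O[Si](CC)(CC)CC | intermediate
10 | prenyl bromide | CC(C)=CCBr | starting material
11 | (6S)-2-(3-methylbut-2-en-1-yl)-4-(triethylsilyloxy)-6-[2-(triethylsilyloxy)propan-2-yl]cyclohexane-1,3-dione | O=C1C(CC=C(C)C)C(=O)[C@@H](CC1O[Si](CC)(CC)CC)C(C)(C)O[Si](CC)(CC)CC | intermediate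
12 | propiolic acid | OC(=O)C#C | starting material
13 | chloromethyl prop-2-ynoate | ClCOC(=O)C#C | intermediate
14 | propioloyloxymethyl vinylogous ester (tether on the enol oxygen next to C-6) | C#CC(=O)OCOC1=C(CC=C(C)C)C(=O)C(O[Si](CC)(CC)CC)C[C@H]1C(C)(C)O[Si](CC)(CC)CC | intermediate
15 | propioloyloxymethyl dienol ether of the silyloxy prenyl cyclohexadiene (key-step precursor) | C#CC(=O)OCOC1=C(CC=C(C)C)C(O[Si](C)(C)C(C)(C)C)=C(O[Si](CC)(CC)CC)C[C@H]1C(C)(C)O[Si](CC)(CC)CC | intermediate
16 | bicyclo[2.2.2]octadiene fused to a methylene-acetal 1,3-dioxan-4-one (key-step product) | O=C1OCO[C@@]2(C(CC=C(C)C)=C(O[Si](C)(C)C(C)(C)C)[C@]3(O[Si](CC)(CC)CC)C=C12)[C@@H](C3)C(C)(C)O[Si](CC)(CC)CC | intermediate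
17 | oxolane ketone with dioxanone and bridgehead OTES | C1OC(=O)C2=C[C@]3(O[Si](CC)(CC)CC)C[C@H]4C(C)(C)O[C@@](CC=C(C)C)(C3=O)[C@@]24O1 | intermediate
18 | oxolane ketone with dioxanone and free bridgehead OH | C1OC(=O)C2=C[C@]3(O)C[C@H]4C(C)(C)O[C@@](CC=C(C)C)(C3=O)[C@@]24O1 | intermediate
19 | cage β-hydroxy acid | OC(=O)C1=C[C@]3(O)C[C@H]4C(C)(C)O[C@@](CC=C(C)C)(C3=O)[C@@]14O | intermediate
20 | 2,6-dimethoxy-1,4-benzoquinone | COC1=CC(=O)C=C(OC)C1=O | starting material
21 | 2,6-dihydroxy-1,4-benzoquinone | O=C1C=C(O)C(=O)C(O)=C1 | intermediate
22 | 3-methylbut-2-enal | CC(C)=CC=O | starting material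
23 | 7-hydroxy-2,2-dimethyl-2H-chromene-5,8-dione | O=C1C=C(O)C(=O)C2=C1C=CC(C)(C)O2 | intermediate
24 | 7-hydroxy-2,2-dimethyl-6-(3-methylbut-2-en-1-yl)-2H-chromene-5,8-dione | CC(C)=CCC1=C(O)C(=O)C2=C(C=CC(C)(C)O2)C1=O | intermediate
25 | acyloxyquinone (7-O-ester of 24 with 19) | CC(C)=CCC1=C(OC(=O)C2=C[C@]3(O)C[C@H]4C(C)(C)O[C@@](CC=C(C)C)(C3=O)[C@@]24O)C(=O)C2=C(C=CC(C)(C)O2)C1=O | intermediate
26 | CNP0222516.1 | CC(C)=CC[C@H]1C(=O)C2=C(OC(C)(C)C=C2)C(=O)[C@@]12OC(=O)C1=C[C@]3(O)C[C@H]4C(C)(C)O[C@@](CC=C(C)C)(C3=O)[C@@]14O2 | target

**Step count and risks**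

Total step count: 19. Longest linear sequence: 15 steps (steps 1–8, 10–15 and 19).

Steps most likely to fail:

Step 19 (Proposed new method). The ketal-enol formed by the oxa-Michael addition may expel the carboxylate instead of ketonising, which would leave the ring-opened 7-alkoxyquinone acid; the spiro carbon or C-6 may also settle in the wrong configuration. Fallback, from 19 and 24 back to 26, uses the known silyl triflate-catalysed acetalisation of silylated β-hydroxy acids with carbonyl compounds to 1,3-dioxan-4-ones. Acid 19 is persilylated (TMSCl, imidazole) to the tris(trimethylsilyl) derivative F1, and 24 is converted into its trimethylsilyl ether F2. With catalytic TMSOTf in CH2Cl2 at −78 °C the two should condense at C-7 with loss of hexamethyldisiloxane to the spiro ketal silyl dienol ether F3. In F3 the C-5 oxygen is held as a silyl enol ether, so no enolate is available to expel the carboxylate. Mild aqueous acid then protonates C-6 and removes the silyl groups to give 26.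

Step 13. The electron-poor prenylated carbon may trigger a 1,2-shift of a cage bond from the neighbouring acetal-bearing bridgehead, or be captured by the prenyl alkene or by trifluoroacetate, before the hindered silyl ether oxygen closes the ring. Fallback, from 16 back to 17, splits the event into two known reactions. N-Iodosuccinimide in CH2Cl2 at −78 °C iodinates the silyl enol ether from its open face to give the tertiary α-iodo ketone F4. AgOTf with 2,6-di-tert-butylpyridine then ionises the C–I bond, and the CMe2 silyl ether oxygen closes the oxolane from the opposite face with loss of its silyl group, giving 17.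

Step 12. Cyclisation may be slow because the tether must adopt the s-cis ester conformation, and at the temperature then needed the adduct may aromatise by cycloreversion or the dienol ether may decompose. Fallback, from 11 back to 19, is the intermolecular Diels–Alder reaction; it also avoids the regiochemical question of step 10. Excess TBSOTf with Et3N converts 11 into the tris-silyloxy diene F5 (the common dioxy-allyl cation is deprotonated at C-4). Heating F5 with methyl propiolate (toluene, 80 °C) should give the bicyclo[2.2.2]octadiene methyl ester F6, with the ester carbon on the silyloxy bridgehead through the donor pattern of the diene and addition anti to the side chain. Oxidative cyclisation as in step 13 gives the oxolane ketone methyl ester F7. HF·pyridine removes both bridgehead silyl groups to give the diol ester F8. Me3SnOH (1,2-dichloroethane, 80 °C) hydrolyses the ester to 19.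

**Further compounds**

F1 | step 19 | tris(trimethylsilyl) derivative of 19 (silyl ester and two bridgehead silyl ethers) | C[Si](C)(C)OC(=O)C1=C[C@]3(O[Si](C)(C)C)C[C@H]4C(C)(C)O[C@@](CC=C(C)C)(C3=O)[C@@]14O[Si](C)(C)C
F2 | step 19 | 7-O-trimethylsilyl ether of 24 | CC(C)=CCC1=C(O[Si](C)(C)C)C(=O)C2=C(C=CC(C)(C)O2)C1=O
F3 | step 19 | spiro ketal with C-5 trimethylsilyl dienol ether and bridgehead OTMS | CC(C)=CCC1=C(O[Si](C)(C)C)C2=C(OC(C)(C)C=C2)C(=O)[C@@]13OC(=O)C2=C[C@]4(O[Si](C)(C)C)C[C@H]5C(C)(C)O[C@@](CC=C(C)C)(C4=O)[C@@]25O3
F4 | step 13 | tertiary α-iodo ketone from 16 (iodine on the face away from the side chain) | O=C1OCO[C@@]2([C@@](I)(CC=C(C)C)C(=O)[C@]3(O[Si](CC)(CC)CC)C=C12)[C@@H](C3)C(C)(C)O[Si](CC)(CC)CC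
F5 | step 12 | tris-silyloxy diene from 11 (C-1 OTBS, C-3 OTBS, C-4 OTES) | CC(C)(C)[Si](C)(C)OC1=C(CC=C(C)C)C(O[Si](C)(C)C(C)(C)C)=C(O[Si](CC)(CC)CC)C[C@H]1C(C)(C)O[Si](CC)(CC)CC
F6 | step 12 | intermolecular adduct: bicyclo[2.2.2]octadiene methyl ester with bridgehead OTBS and OTES | CC(C)(C)[Si](C)(C)O[C@@]2(C(CC=C(C)C)=C(O[Si](C)(C)C(C)(C)C)[C@]3(O[Si](CC)(CC)CC)C=C2C(=O)OC)[C@@H](C3)C(C)(C)O[Si](CC)(CC)CC
F7 | step 12 | oxolane ketone methyl ester with bridgehead OTBS and OTES | COC(=O)C1=C[C@]3(O[Si](CC)(CC)CC)C[C@H]4C(C)(C)O[C@@](CC=C(C)C)(C3=O)[C@@]14O[Si](C)(C)C(C)(C)C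
F8 | step 12 | oxolane ketone methyl ester with both bridgehead OH free | COC(=O)C1=C[C@]3(O)C[C@H]4C(C)(C)O[C@@](CC=C(C)C)(C3=O)[C@@]14O
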